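The pyranone ring is cut at C3–C4 and at O1–C8a (chromanone numbering). This leaves a C4–C4a–C8a bis-electrophile, 2-fluoro-3,6-dimethoxybenzoyl chloride, and an O1–C2–C3 bis-nucleophile, the methyl-side enolate of heptadecan-2-one. The key step exploits the 1,3-relation of the C4 carbonyl to the oxygen-bearing C2 and the ortho placement of C4 and O1 on the benzene ring: C-acylation gives a 1,3-diketonate whose oxygen then displaces the ortho fluoride, so the complete chromone forms in one flask from two achiral pieces. An enantioselective CuH conjugate reduction of the flat chromone then sets C2 (R), and demethylation frees the hydroquinone.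

Key step: step 3

Assumption: 1 and 6 are bought; in step 4 the ligand antipode must send hydride to the Si face of C2, is written as the (S)-ligand, and is exchanged for the (R)-ligand if the sense of induction proves reversed.

Step 1
Reactants: 1 2-fluoro-1,4-dimethoxybenzene
Product: 4 2-fluoro-3,6-dimethoxybenzoic acid, via aryllithium 2 (not isolated), via lithium carboxylate 3 (not isolated)
Conditions: n-BuLi (1.05 equiv), THF, −78 °C, 1 h; CO2 (gas), −78 °C → rt; then 1 M HCl
Reagents that add atoms: carbon dioxide, O=C=O
Why: Directed ortho-metalation removes the single ring proton flanked by fluorine and a methoxy group, the most acidic one, and the aryllithium, kept at −78 °C so that it does not lose LiF to an aryne, is carboxylated by CO2.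

Step 2
Reactants: 4 2-fluoro-3,6-dimethoxybenzoic acid
Product: 5 2-fluoro-3,6-dimethoxybenzoyl chloride
Conditions: (COCl)2 (1.5 equiv), DMF (cat.), CH2Cl2, 0 °C → rt; evaporation, used crude
Reagents that add atoms: oxalyl chloride, ClC(=O)C(=O)Cl
Why: Acid chloride formation by way of the chloroiminium salt from DMF and oxalyl chloride, to which the methyl ethers and the aryl fluoride are inert.

Step 3
Reactants: 6 heptadecan-2-one; 5 2-fluoro-3,6-dimethoxybenzoyl chloride
Product: 9 5,8-dimethoxy-2-pentadecyl-4H-chromen-4-one, via lithium enolate 7 (not isolated), via lithium diketonate 8 (not isolated)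
Conditions: 6 (1.1 equiv), LiN(SiMe3)2 (2.2 equiv), THF, −78 °C; 5 (1.0 equiv), −78 → 0 °C; then DMF, 100 °C (THF distilled off)
Reagents that add atoms: none
Why: LiN(SiMe3)2 at −78 °C removes a methyl proton of 6 to give the terminal enolate 7, whose carbon attacks the acid chloride (bond C3–C4), and the second equivalent of base converts the diketone at once into the chelated lithium diketonate 8; in hot DMF the diketonate oxygen on the alkyl side (the future O1) adds to the fluorine-bearing carbon, the β-position of a vinylogous acyl fluoride, and fluoride leaves as LiF (bond O1–C8a). The closest known reaction type is the one-pot chromone and 4-quinolone synthesis from 2-halobenzoyl chlorides and enolates, a Claisen-type C-acylation followed by intramolecular SNAr. The pyranone ring closes as a six-membered ring by addition–elimination at C8a, formally 6-endo-trig at the C4a=C8a bond of the aryl ketone; attack by the other diketonate oxygen would need a four-membered ring, so only one ring can form. No stereocentre arises, since C2 stays sp2 and is set in step 4. The step needs C- over O-acylation and methyl over methylene enolisation, secured by the lithium enolate in THF, the bulky non-nucleophilic amide base and the return of any enol ester to the diketonate by excess enolate. It also needs displacement of fluoride on a ring that carries two donor methoxy groups, secured by the ortho carbonyl, the intramolecular delivery and the choice of fluoride, far the better leaving group than the methoxy group on the other ortho carbon.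

Step 4
Reactants: 9 5,8-dimethoxy-2-pentadecyl-4H-chromen-4-one
Product: 11 (R)-5,8-dimethoxy-2-pentadecylchroman-4-one, via silyl enol ether 10 (not isolated)
Conditions: Cu(OAc)2·H2O (5 mol %), (S)-DTBM-SEGPHOS (5.5 mol %), (EtO)2MeSiH (2 equiv), toluene, 0 °C → rt; then 1 M HCl, THF, 0 °C
Reagents that add atoms: none
Why: Asymmetric conjugate reduction (1,4-hydrosilylation) by bisphosphine-ligated CuH: hydride adds to C2, the β-carbon of the vinylogous ester, on the Si face selected by the chiral ligand to set C2 as R, the enolate is trapped as silyl enol ether 10, which keeps the C4 carbonyl from over-reduction, and mild acid hydrolysis returns the ketone.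

Step 5
Reactants: 11 (R)-5,8-dimethoxy-2-pentadecylchroman-4-one
Product: 13 (R)-5,8-dihydroxy-2-pentadecylchroman-4-one, via bis(dibromoboryl) ether 12 (not isolated)
Conditions: BBr3 (4 equiv), CH2Cl2, −78 → 0 °C, argon; then H2O, 0 °C
Reagents that add atoms: none
Why: Lewis acid ether cleavage: BBr3 binds the two methoxy oxygens (the C5 one with chelation to the C4 carbonyl), bromide removes the methyl groups by SN2 and water hydrolyses the aryloxyboron species 12, while O1, a weakly basic vinylogous ester oxygen on a secondary non-benzylic carbon, should stay bound to C2 so that the configuration is kept.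

Compound list
1 | 2-fluoro-1,4-dimethoxybenzene | COc1ccc(OC)c(F)c1 | starting material
2 | (2-fluoro-3,6-dimethoxyphenyl)lithium, formed in the flask | COc1ccc(OC)c(F)c1[Li] | intermediate
3 | lithium 2-fluoro-3,6-dimethoxybenzoate, formed in the flask | COc1ccc(OC)c(F)c1C(=O)[O-].[Li+] | intermediate
4 | 2-fluoro-3,6-dimethoxybenzoic acid | COc1ccc(OC)c(F)c1C(=O)O | intermediate
5 | 2-fluoro-3,6-dimethoxybenzoyl chloride | COc1ccc(OC)c(F)c1C(Cl)=O | intermediate
6 | heptadecan-2-one | CCCCCCCCCCCCCCCC(C)=O | starting material
7 | lithium heptadec-1-en-2-olate, formed in the flask | CCCCCCCCCCCCCCCC(=C)[O-].[Li+] | intermediate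
8 | lithium enolate of 1-(2-fluoro-3,6-dimethoxyphenyl)octadecane-1,3-dione, formed in the flask | CCCCCCCCCCCCCCCC([O-])=CC(=O)c1c(F)c(OC)ccc1OC.[Li+] | intermediate
9 | 5,8-dimethoxy-2-pentadecyl-4H-chromen-4-one | CCCCCCCCCCCCCCCC1=CC(=O)c2c(OC)ccc(OC)c2O1 | intermediate
10 | (R)-4-[diethoxy(methyl)silyloxy]-5,8-dimethoxy-2-pentadecyl-2H-chromene, formed in the flask | CCCCCCCCCCCCCCC[C@@H]1C=C(O[Si](C)(OCC)OCC)c2c(OC)ccc(OC)c2O1 | intermediate
11 | (R)-5,8-dimethoxy-2-pentadecylchroman-4-one | CCCCCCCCCCCCCCC[C@@H]1CC(=O)c2c(OC)ccc(OC)c2O1 | intermediate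
12 | (R)-5,8-bis(dibromoboryloxy)-2-pentadecylchroman-4-one, formed in the flask | CCCCCCCCCCCCCCC[C@@H]1CC(=O)c2c(OB(Br)Br)ccc(OB(Br)Br)c2O1 | intermediate
13 | (R)-5,8-dihydroxy-2-pentadecylchroman-4-one | CCCCCCCCCCCCCCC[C@@H]1CC(=O)c2c(O)ccc(O)c2O1 | target

Total step count: 5. Longest linear sequence: 5 steps (1 → 4 → 5 → 9 → 11 → 13); ketone 6 enters at step 3.

Steps most likely to fail

Step 3. The enolate may be acylated on oxygen, the excess amide base may consume the acid chloride, and the fluoride displacement on the donor-substituted ring may be slow enough for retro-Claisen cleavage of the diketonate to compete. The fallback sets out from 5 and comes back at 9. The carbon nucleophile is changed to a β-keto ester, whose ester group enforces C-acylation and is removed afterwards. Acid chloride 5 and commercial methyl 3-oxooctadecanoate are combined with MgCl2 and Et3N in MeCN (0 °C → rt) to give methyl 2-(2-fluoro-3,6-dimethoxybenzoyl)-3-oxooctadecanoate F1. K2CO3 in DMF at 80 °C, added to the same flask, should close the ring to methyl 5,8-dimethoxy-4-oxo-2-pentadecyl-4H-chromene-3-carboxylate F2. Heating in aqueous H2SO4/AcOH should hydrolyse the ester to 5,8-dimethoxy-4-oxo-2-pentadecyl-4H-chromene-3-carboxylic acid F3, which loses CO2 under the same conditions to give 9.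

Step 4. Hydride delivery may show poor facial selectivity at C2, or reduction of the C4 carbonyl may compete if ketone is set free before the silane is spent. The fallback sets out from 9 and comes back at 11. Asymmetric catalysis is replaced by resolution. Conjugate reduction of 9 with LiBH(s-Bu)3 (THF, −78 °C) should give racemic 5,8-dimethoxy-2-pentadecylchroman-4-one F4. Preparative chromatography on a chiral stationary phase then separates 11 from (S)-5,8-dimethoxy-2-pentadecylchroman-4-one F5, which is set aside.

Step 5. The Lewis acid may open the pyranone ring at O1–C2 and so erode the configuration at C2, or the C8 methyl ether may be cleaved incompletely. The fallback sets out from 9 and comes back at 13. The methyl ethers are removed before the stereocentre exists and replaced by silyl ethers that come off without Lewis acid or base. BBr3 in CH2Cl2 on chromone 9 should give 5,8-dihydroxy-2-pentadecyl-4H-chromen-4-one F6. TBSOTf and 2,6-lutidine should give 5,8-bis(tert-butyldimethylsilyloxy)-2-pentadecyl-4H-chromen-4-one F7. The CuH reduction of step 4 should give, by way of (R)-5,8-bis(tert-butyldimethylsilyloxy)-4-[diethoxy(methyl)silyloxy]-2-pentadecyl-2H-chromene F8, the ketone (R)-5,8-bis(tert-butyldimethylsilyloxy)-2-pentadecylchroman-4-one F9. HF·pyridine in THF at 0 °C then removes both silyl groups to give 13.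

Further compounds
F1 | step 3 | methyl 2-(2-fluoro-3,6-dimethoxybenzoyl)-3-oxooctadecanoate | CCCCCCCCCCCCCCCC(=O)C(C(=O)OC)C(=O)c1c(F)c(OC)ccc1OC
F2 | step 3 | methyl 5,8-dimethoxy-4-oxo-2-pentadecyl-4H-chromene-3-carboxylate | CCCCCCCCCCCCCCCC1=C(C(=O)OC)C(=O)c2c(OC)ccc(OC)c2O1
F3 | step 3 | 5,8-dimethoxy-4-oxo-2-pentadecyl-4H-chromene-3-carboxylic acid | CCCCCCCCCCCCCCCC1=C(C(=O)O)C(=O)c2c(OC)ccc(OC)c2O1
F4 | step 4 | racemic 5,8-dimethoxy-2-pentadecylchroman-4-one | CCCCCCCCCCCCCCCC1CC(=O)c2c(OC)ccc(OC)c2O1
F5 | step 4 | (S)-5,8-dimethoxy-2-pentadecylchroman-4-one | CCCCCCCCCCCCCCC[C@H]1CC(=O)c2c(OC)ccc(OC)c2O1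
F6 | step 5 | 5,8-dihydroxy-2-pentadecyl-4H-chromen-4-one | CCCCCCCCCCCCCCCC1=CC(=O)c2c(O)ccc(O)c2O1
F7 | step 5 | 5,8-bis(tert-butyldimethylsilyloxy)-2-pentadecyl-4H-chromen-4-one | CCCCCCCCCCCCCCCC1=CC(=O)c2c(O[Si](C)(C)C(C)(C)C)ccc(O[Si](C)(C)C(C)(C)C)c2O1
F8 | step 5 | (R)-5,8-bis(tert-butyldimethylsilyloxy)-4-[diethoxy(methyl)silyloxy]-2-pentadecyl-2H-chromene | CCCCCCCCCCCCCCC[C@@H]1C=C(O[Si](C)(OCC)OCC)c2c(O[Si](C)(C)C(C)(C)C)ccc(O[Si](C)(C)C(C)(C)C)c2O1
F9 | step 5 | (R)-5,8-bis(tert-butyldimethylsilyloxy)-2-pentadecylchroman-4-one | CCCCCCCCCCCCCCC[C@@H]1CC(=O)c2c(O[Si](C)(C)C(C)(C)C)ccc(O[Si](C)(C)C(C)(C)C)c2O1
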